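**Retrosynthetic overview**

1. Last bonds: the seven O–allyl bonds (global deallylation), then the ester bond between the C3 carboxyl of a (1R,2S)-1-aryl-1,2-dihydronaphthalene-2,3-dicarboxylic acid 2-allyl ester and the hydroxyl of diallyl L-malate.
2. Ring B (C1–C2–C3–C4–C4a–C8a) is made in one operation from a trans-γ-aryl paraconate and 3,4-bis(allyloxy)benzaldehyde. The paraconate carries C1–C2–C3, with C1–O held in a temporary γ-lactone with the C3 carboxyl. C3=C4 forms by lactone-enolate aldol condensation and C8a–C1 by acid-triggered lactone ionisation and Friedel–Crafts closure, a formal [3+3] annulation that sets C1 and unmasks only the C3 acid.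
3. Enabling feature: the oxygen para to C1 on the pendant catechol ring makes the benzylic C1–O bond ionisable; the C6 oxygen of ring A is para to C8a and makes that carbon the nucleophile; C3 (α to a carboxyl) and C4 (aldehyde level, non-enolisable) are a natural aldol pair.
4. The paraconate comes from an Evans syn-aldol of a succinate imide with the same aldehyde (C2 stereocentre); the malate centre comes from L-malic acid.
5. Ring order: temporary γ-lactone (step 3), then ring B (step 6); both benzene rings are bought.

Key step: step 6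

Remark: locants C1–C4, C4a and C8a are those of the 1,2-dihydronaphthalene-2,3-dicarboxylic acid core (C1 = CH–aryl, C2 = CH–CO2H, C3 = C–CO2R, C4 = CH=) and are used for the corresponding carbons of every precursor. The C1 configuration of the lactone intermediates is not relayed to the target, because C1 passes through a planar cation in the key step.

**Route**

Step 1
Reactants: 1 3,4-dihydroxybenzaldehyde
Product: 2 3,4-bis(allyloxy)benzaldehyde
Conditions: allyl bromide (2.5 equiv), K2CO3, DMF, 60 °C
Reagents that add atoms: allyl bromide, C=CCBr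
Why: Williamson ether synthesis on both phenoxides should give the bis-allyl ether, which serves as the source of both aryl rings.

Step 2
Reactants: 3 (R)-4-benzyl-2-oxazolidinone; 4 methyl 4-chloro-4-oxobutanoate
Product: 5 (R)-4-benzyl-3-(4-methoxy-4-oxobutanoyl)oxazolidin-2-one
Conditions: n-BuLi, THF, −78 °C; then 4, −78 → 0 °C
Reagents that add atoms: none
Why: N-acylation of the lithiated oxazolidinone by the acid chloride is the standard imide formation and leaves the methyl ester untouched at low temperature.

Step 3
Reactants: 5 (R)-4-benzyl-3-(4-methoxy-4-oxobutanoyl)oxazolidin-2-one; 2 3,4-bis(allyloxy)benzaldehyde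
Product: 7 (R)-4-benzyl-3-{(2R,3R)-2-[3,4-bis(allyloxy)phenyl]-5-oxotetrahydrofuran-3-carbonyl}oxazolidin-2-one, via syn-aldol adduct 6 (not isolated)
Conditions: Bu2BOTf, i-Pr2NEt, CH2Cl2, 0 °C; 2, −78 → 0 °C; pH 7 buffer, MeOH, 30% H2O2, 0 °C; then PPTS (cat.), toluene, 60 °C
Reagents that add atoms: none
Why: The Evans syn-aldol of the Z-boron enolate through a Zimmerman–Traxler chair, on the face away from the benzyl group of the (R)-auxiliary, should set C2 (and C1) as 2R,3R, and the γ-hydroxy methyl ester then closes (5-exo-trig acyl substitution) to the trans-lactone.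

Step 4
Reactants: 7 (R)-4-benzyl-3-{(2R,3R)-2-[3,4-bis(allyloxy)phenyl]-5-oxotetrahydrofuran-3-carbonyl}oxazolidin-2-one
Product: 9 (2R,3R)-2-[3,4-bis(allyloxy)phenyl]-5-oxotetrahydrofuran-3-carboxylic acid, via peroxy acid 8 (not isolated)
Conditions: LiOH, 30% H2O2, THF/H2O 3:1, 0 °C; aq. Na2SO3; 1 M HCl to pH 2
Reagents that add atoms: hydrogen peroxide (as lithium hydroperoxide), OO
Why: Hydroperoxide attacks the exocyclic imide carbonyl selectively (standard auxiliary cleavage, sulfite then reduces the peroxy acid) without enolising C2, and the auxiliary is recovered.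

Step 5
Reactants: 9 (2R,3R)-2-[3,4-bis(allyloxy)phenyl]-5-oxotetrahydrofuran-3-carboxylic acid
Product: 10 allyl (2R,3R)-2-[3,4-bis(allyloxy)phenyl]-5-oxotetrahydrofuran-3-carboxylate
Conditions: allyl bromide, KHCO3, DMF, rt
Reagents that add atoms: allyl bromide, C=CCBr
Why: SN2 O-alkylation of the carboxylate under a base too weak to enolise the ester should preserve the lactone and the C2 centre.

Step 6
Reactants: 10 allyl (2R,3R)-2-[3,4-bis(allyloxy)phenyl]-5-oxotetrahydrofuran-3-carboxylate; 2 3,4-bis(allyloxy)benzaldehyde
Product: 13 (1R,2S)-6,7-bis(allyloxy)-1-[3,4-bis(allyloxy)phenyl]-1,2-dihydronaphthalene-2,3-dicarboxylic acid 2-allyl ester (free acid at C3), via aldol adduct 11 (not isolated), via arylidene lactone 12 (not isolated)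
Conditions: i) LiN(SiMe3)2 (1.05 equiv), THF, −78 °C; then 2 (1.1 equiv), −78 °C; ii) CH2Cl2, TFA (excess), −78 °C → rt
Reagents that add atoms: none
Why: LiN(SiMe3)2 removes the lactone α-proton at C3 (a γ-lactone is several pKa units more acidic than the acyclic allyl ester at C2) and the enolate adds to the non-enolisable aldehyde 2 to form C3–C4; TFA then dehydrates the p-alkoxybenzylic aldol 11 by E1 to the (E)-arylidene lactone 12 and ionises the benzylic lactone C1–O bond (alkyl–oxygen cleavage, as for p-alkoxybenzyl esters), whereupon C8a of ring A captures the cation and the C3 carboxylic acid is set free. The closest known reaction types are the lactone-enolate aldol condensation and the acid-induced rearrangement of α-arylidene-γ-aryl lactones, of hydroxycinnamate 8–8′ dilactones and of 2,5-diaryltetrahydrofuran lignans to 1-aryl-1,2-dihydronaphthalenes. Ring B closes by a cationic 6-endo-trig Friedel–Crafts alkylation, which the E geometry of C3=C4 (C4a cis to C2) makes possible. C1 is formed from a planar cation, so its configuration in 10 is irrelevant, and the C2 stereocentre should steer ring A to the face anti to the C2 ester, giving the 1,2-trans (1R,2S) product with both substituents pseudo-axial. The step needs site-selective enolisation (secured by the acidity difference and by the cold acid quench, so that the aldolate cannot translactonise onto the allyl ester), attack at the ring A carbon para to the C6 allyloxy group rather than ortho to it (electronic and steric preference), and retention of C2 (TFA does not C-protonate cinnamates, so an elimination product of the C1 cation cannot re-enter as racemate). Because only the lactone carboxyl is unmasked, the two carboxyls of the product are differentiated for the malate esterification.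

Step 7
Reactants: 14 L-malic acid
Product: 15 diallyl (S)-2-hydroxysuccinate (diallyl L-malate)
Conditions: allyl alcohol (excess), TsOH·H2O (cat.), toluene, reflux, Dean–Stark
Reagents that add atoms: allyl alcohol, C=CCO
Why: Fischer esterification with azeotropic removal of water should esterify both carboxyls without touching the stereocentre, the secondary hydroxyl being outcompeted by the excess primary alcohol.

Step 8
Reactants: 13 (1R,2S)-6,7-bis(allyloxy)-1-[3,4-bis(allyloxy)phenyl]-1,2-dihydronaphthalene-2,3-dicarboxylic acid 2-allyl ester; 15 diallyl (S)-2-hydroxysuccinate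
Product: 16 diallyl (S)-2-{[(1R,2S)-6,7-bis(allyloxy)-1-[3,4-bis(allyloxy)phenyl]-2-(allyloxycarbonyl)-1,2-dihydronaphthalene-3-carbonyl]oxy}succinate
Conditions: EDC·HCl, DMAP, CH2Cl2, 0 °C → rt
Reagents that add atoms: none
Why: Steglich esterification of the only free carboxylic acid (C3) should acylate the malate hydroxyl with retention of the (S) centre, since its C–O bond is not broken.

Step 9
Reactants: 16 diallyl (S)-2-{[(1R,2S)-6,7-bis(allyloxy)-1-[3,4-bis(allyloxy)phenyl]-2-(allyloxycarbonyl)-1,2-dihydronaphthalene-3-carbonyl]oxy}succinate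
Product: 17 (S)-2-{[(1R,2S)-2-carboxy-1-(3,4-dihydroxyphenyl)-6,7-dihydroxy-1,2-dihydronaphthalene-3-carbonyl]oxy}succinic acid (target)
Conditions: Pd(PPh3)4 (10 mol %), morpholine (14 equiv), degassed THF, rt, argon; then 1 M HCl
Reagents that add atoms: none
Why: Tsuji–Trost allyl transfer from zerovalent palladium π-allyl intermediates to morpholine should remove the four aryl allyl ethers and three allyl esters under near-neutral conditions that neither reduce C3=C4 nor epimerise C2.

**Compound list**

1 | 3,4-dihydroxybenzaldehyde | O=Cc1ccc(O)c(O)c1 | starting material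
2 | 3,4-bis(allyloxy)benzaldehyde | O=Cc1ccc(OCC=C)c(OCC=C)c1 | intermediate
3 | (R)-4-benzyl-2-oxazolidinone | O=C1N[C@H](Cc2ccccc2)CO1 | starting material
4 | methyl 4-chloro-4-oxobutanoate | COC(=O)CCC(Cl)=O | starting material
5 | (R)-4-benzyl-3-(4-methoxy-4-oxobutanoyl)oxazolidin-2-one | COC(=O)CCC(=O)N1[C@H](Cc2ccccc2)COC1=O | intermediate
6 | (R)-4-benzyl-3-[(2R,3R)-3-[3,4-bis(allyloxy)phenyl]-3-hydroxy-2-(2-methoxy-2-oxoethyl)propanoyl]oxazolidin-2-one (syn-aldol adduct) | COC(=O)C[C@@H](C(=O)N1[C@H](Cc2ccccc2)COC1=O)[C@H](c1ccc(OCC=C)c(OCC=C)c1)O | intermediate (not isolated)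
7 | (R)-4-benzyl-3-{(2R,3R)-2-[3,4-bis(allyloxy)phenyl]-5-oxotetrahydrofuran-3-carbonyl}oxazolidin-2-one | O=C1C[C@@H](C(=O)N2[C@H](Cc3ccccc3)COC2=O)[C@H](c2ccc(OCC=C)c(OCC=C)c2)O1 | intermediate
8 | (2R,3R)-2-[3,4-bis(allyloxy)phenyl]-5-oxotetrahydrofuran-3-carboperoxoic acid | O=C1C[C@@H](C(=O)OO)[C@H](c2ccc(OCC=C)c(OCC=C)c2)O1 | intermediate (not isolated)
9 | (2R,3R)-2-[3,4-bis(allyloxy)phenyl]-5-oxotetrahydrofuran-3-carboxylic acid | O=C1C[C@@H](C(=O)O)[C@H](c2ccc(OCC=C)c(OCC=C)c2)O1 | intermediate
10 | allyl (2R,3R)-2-[3,4-bis(allyloxy)phenyl]-5-oxotetrahydrofuran-3-carboxylate | O=C1C[C@@H](C(=O)OCC=C)[C@H](c2ccc(OCC=C)c(OCC=C)c2)O1 | intermediate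
11 | allyl (2R,3R)-4-{[3,4-bis(allyloxy)phenyl](hydroxy)methyl}-2-[3,4-bis(allyloxy)phenyl]-5-oxotetrahydrofuran-3-carboxylate (epimers at C4 of the lactone and at the carbinol carbon) | O=C1C(C(O)c2ccc(OCC=C)c(OCC=C)c2)[C@@H](C(=O)OCC=C)[C@H](c2ccc(OCC=C)c(OCC=C)c2)O1 | intermediate (not isolated)
12 | allyl (2R,3R,E)-4-[3,4-bis(allyloxy)benzylidene]-2-[3,4-bis(allyloxy)phenyl]-5-oxotetrahydrofuran-3-carboxylate | O=C1/C(=C/c2ccc(OCC=C)c(OCC=C)c2)[C@@H](C(=O)OCC=C)[C@H](c2ccc(OCC=C)c(OCC=C)c2)O1 | intermediate (not isolated)
13 | (1R,2S)-6,7-bis(allyloxy)-1-[3,4-bis(allyloxy)phenyl]-1,2-dihydronaphthalene-2,3-dicarboxylic acid 2-allyl ester | OC(=O)C1=Cc2cc(OCC=C)c(OCC=C)cc2[C@@H](c2ccc(OCC=C)c(OCC=C)c2)[C@@H]1C(=O)OCC=C | intermediate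
14 | L-malic acid, (S)-2-hydroxysuccinic acid | OC(=O)C[C@H](O)C(=O)O | starting material
15 | diallyl (S)-2-hydroxysuccinate | C=CCOC(=O)C[C@H](O)C(=O)OCC=C | intermediate
16 | diallyl (S)-2-{[(1R,2S)-6,7-bis(allyloxy)-1-[3,4-bis(allyloxy)phenyl]-2-(allyloxycarbonyl)-1,2-dihydronaphthalene-3-carbonyl]oxy}succinate | C=CCOC(=O)C[C@H](OC(=O)C1=Cc2cc(OCC=C)c(OCC=C)cc2[C@@H](c2ccc(OCC=C)c(OCC=C)c2)[C@@H]1C(=O)OCC=C)C(=O)OCC=C | intermediate
17 | (S)-2-{[(1R,2S)-2-carboxy-1-(3,4-dihydroxyphenyl)-6,7-dihydroxy-1,2-dihydronaphthalene-3-carbonyl]oxy}succinic acid | O=C(O)C[C@H](OC(=O)C1=Cc2cc(O)c(O)cc2[C@@H](c2ccc(O)c(O)c2)[C@@H]1C(=O)O)C(=O)O | target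

**Step count and risks**

Total steps: 9. Longest linear sequence: 7 (steps 2, 3, 4, 5, 6, 8, 9; equally 1, 3, 4, 5, 6, 8, 9).

Steps most likely to fail:

Step 6. The base could remove the C2 proton instead of the C3 proton, which would open the lactone by β-elimination and destroy the C2 stereocentre. The lithium aldolate could translactonise onto the allyl ester before the acid quench. In the acid stage the C1 cation could lose a proton instead of being captured by ring A. The fallback sets out from acid 9. Its dianion (LiN(SiMe3)2, 2.2 equiv, THF, −78 °C) has the C2 proton shielded as a carboxylate α-proton, so the elimination channel is closed. Aldol addition to 2 should give (2R,3R)-4-{[3,4-bis(allyloxy)phenyl](hydroxy)methyl}-2-[3,4-bis(allyloxy)phenyl]-5-oxotetrahydrofuran-3-carboxylic acid F1. Allyl bromide and KHCO3 in DMF then convert F1 into the aldol ester 11, where the fallback comes back to the route. Compound 11 is now isolated and taken to 13 by the TFA stage of step 6 on its own, in CH2Cl2 without THF.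

Step 8. The hindered, weakly nucleophilic malate hydroxyl may be acylated too slowly, so that the activated acid rearranges to an N-acylurea. DMAP may also cause β-elimination of the acylated malate, or epimerisation at C2 or migration of the C3=C4 bond in the activated acid. The fallback sets out from 13 and reverses the roles of the partners. (R)-Malic acid (commercial) is esterified as in step 7 to diallyl (R)-2-hydroxysuccinate F2. A Mitsunobu reaction of 13 with F2 (PPh3, DIAD, THF, 0 °C) uses the C3 carboxylate as nucleophile under neutral conditions and should invert the malate centre to (S), coming back at 16.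

Step 9. Cleavage of the four aryl allyl ethers may stall after the faster ester cleavage. The π-allyl palladium intermediate may C-allylate the liberated electron-rich catechol rings. The free catechols may oxidise in the amine medium. The fallback sets out from 16 and uses isomerisation instead of allyl transfer. RhCl(PPh3)3 (cat.) in toluene at 80 °C should move all seven double bonds into conjugation with oxygen, giving the heptakis(prop-1-enyl) isomer of 16 F3, a set of enol ethers and enol esters. Mild hydrolysis (0.5 M HCl, THF/H2O, rt) then releases the phenols and acids and comes back at target 17.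

**Further compounds**

F1 | step 6 | (2R,3R)-4-{[3,4-bis(allyloxy)phenyl](hydroxy)methyl}-2-[3,4-bis(allyloxy)phenyl]-5-oxotetrahydrofuran-3-carboxylic acid (epimers at C4 of the lactone and at the carbinol carbon) | O=C1C(C(O)c2ccc(OCC=C)c(OCC=C)c2)[C@@H](C(=O)O)[C@H](c2ccc(OCC=C)c(OCC=C)c2)O1
F2 | step 8 | diallyl (R)-2-hydroxysuccinate | C=CCOC(=O)C[C@@H](O)C(=O)OCC=C
F3 | step 9 | bis(prop-1-enyl) (S)-2-{[(1R,2S)-6,7-bis(prop-1-enyloxy)-1-[3,4-bis(prop-1-enyloxy)phenyl]-2-(prop-1-enyloxycarbonyl)-1,2-dihydronaphthalene-3-carbonyl]oxy}succinate (E/Z mixture at the enol double bonds) | CC=COC(=O)C[C@H](OC(=O)C1=Cc2cc(OC=CC)c(OC=CC)cc2[C@@H](c2ccc(OC=CC)c(OC=CC)c2)[C@@H]1C(=O)OC=CC)C(=O)OC=CC
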